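**Retrosynthetic overview**
1. The target is the 20-methylhenicosyl ester of 2,3-dihydroxybenzoic acid; the last disconnection removes two O-benzyl groups from the catechol oxygens (hydrogenolysis).
2. Key disconnection: the C8–C9 bond of the alcohol chain (C1 = OCH2), a bond between two plain CH2 groups. It is cut homolytically into two primary alkyl radicals of like polarity, each traced back to a carboxylic acid one carbon longer, activated as its N-hydroxyphthalimide ester and losing CO2.
3. Enabling feature: C2–C19 is an unbranched polymethylene run without heteroatoms or stereocentres, so any of its CH2–CH2 bonds can come from a radical–radical union. The cut at C8–C9 gives the iso-fatty acid 13-methyltetradecanoic acid (it brings the isopropyl end C20/C21) and a C9 ω-aroyloxy acid. In the latter, the ester oxygen and the benzyl-protected catechol ring sit eight carbons from the radical centre and are inert to reduction.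
4. The C9 acid comes from 9-bromononan-1-ol by carboxylate O-alkylation (this forms the ester C–O bond) and oxidation of the alcohol to the acid.
5. Rings: no ring is formed anywhere; the only ring, the benzene ring of the catechol, is bought with 2,3-dihydroxybenzoic acid.

Key step: step 6

Remark: the target has no stereocentre, so no stereocontrol is needed; 13-methyltetradecanoic acid (iso-C15:0) is assumed to be purchasable as a fatty-acid standard.

**Step 1**
Reactants: 1 2,3-dihydroxybenzoic acid
Product: 3 2,3-bis(benzyloxy)benzoic acid, via benzyl 2,3-bis(benzyloxy)benzoate 2 (not isolated)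
Conditions: BnBr (3.5 equiv), K2CO3, acetone, reflux; filter, concentrate; then aq. NaOH, MeOH, reflux; HCl to pH 2
Reagents that add atoms: benzyl bromide, BrCc1ccccc1; sodium hydroxide, [Na+].[OH-] (its oxygen ends in the carboxyl group)
Why: Williamson O-benzylation of the carboxylate and both phenols followed by saponification of the benzyl ester only should give the acid, because aryl benzyl ethers are inert to hydroxide.

**Step 2**
Reactants: 3 2,3-bis(benzyloxy)benzoic acid; 4 9-bromononan-1-ol
Product: 5 9-hydroxynonyl 2,3-bis(benzyloxy)benzoate
Conditions: K2CO3, DMF, 60 °C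
Reagents that add atoms: none
Why: SN2 O-alkylation of the potassium carboxylate by the primary bromide should be chemoselective, because carbonate does not deprotonate the aliphatic alcohol.

**Step 3**
Reactants: 5 9-hydroxynonyl 2,3-bis(benzyloxy)benzoate
Product: 7 9-{[2,3-bis(benzyloxy)benzoyl]oxy}nonanoic acid, via 9-oxononyl 2,3-bis(benzyloxy)benzoate 6 (not isolated)
Conditions: TEMPO (20 mol %), PhI(OAc)2 (2.2 equiv), MeCN/CH2Cl2/H2O, rt
Reagents that add atoms: water, O (second carboxyl oxygen, via the aldehyde hydrate)
Why: TEMPO/PhI(OAc)2 oxidation (oxoammonium oxidation of the primary alcohol to the aldehyde, then of its hydrate to the acid) should leave the benzyl ethers and the benzoate untouched.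

**Step 4**
Reactants: 7 9-{[2,3-bis(benzyloxy)benzoyl]oxy}nonanoic acid
Product: 8 1,3-dioxoisoindolin-2-yl 9-{[2,3-bis(benzyloxy)benzoyl]oxy}nonanoate
Conditions: N-hydroxyphthalimide (1.1 equiv), DIC (1.1 equiv), DMAP (10 mol %), CH2Cl2, rt
Reagents that add atoms: N-hydroxyphthalimide, O=C1c2ccccc2C(=O)N1O
Why: Steglich-type carbodiimide esterification of the acid with N-hydroxyphthalimide should give the redox-active ester.

**Step 5**
Reactants: 9 13-methyltetradecanoic acid
Product: 10 1,3-dioxoisoindolin-2-yl 13-methyltetradecanoate
Conditions: N-hydroxyphthalimide (1.1 equiv), DIC (1.1 equiv), DMAP (10 mol %), CH2Cl2, rt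
Reagents that add atoms: N-hydroxyphthalimide, O=C1c2ccccc2C(=O)N1O
Why: The same Steglich-type carbodiimide esterification should convert the fatty acid into its redox-active ester.

**Step 6**
Reactants: 8 1,3-dioxoisoindolin-2-yl 9-{[2,3-bis(benzyloxy)benzoyl]oxy}nonanoate (3 equiv); 10 1,3-dioxoisoindolin-2-yl 13-methyltetradecanoate (1 equiv)
Product: 11 20-methylhenicosyl 2,3-bis(benzyloxy)benzoate
Conditions: NiCl2·6H2O (20 mol %), 2,2':6',2''-terpyridine (20 mol %), AgNO3 (30 mol %), NaI, DMF, (+)Zn/(−)RVC, undivided cell, constant current, rt; aq. HCl work-up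
Reagents that add atoms: none
Why: Each N-acyloxyphthalimide accepts one electron (from the cathode or from low-valent Ni–terpyridine) and its radical anion fragments to phthalimide anion, CO2 and a primary alkyl radical; one radical is captured by nickel, the second adds to the alkyl–Ni species, and reductive elimination from the dialkyl–Ni(III) complex forms the C8–C9 σ-bond while the zinc anode supplies the electrons. The closest known reaction type is the Ni-electrocatalytic doubly decarboxylative C(sp3)–C(sp3) cross-coupling of two primary redox-active esters, the reductive counterpart of a mixed Kolbe electrolysis. No ring is closed and no stereocentre is formed, because both carbons end as CH2 groups of an achiral chain. The step needs cross- over homo-coupling selectivity, which is statistical for two unhindered primary radicals and is therefore secured by using the cheaply made partner 8 in threefold excess over 10; the two symmetrical homocoupling by-products (a hydrocarbon and a diester) differ clearly in polarity from the monoester 11. It also needs chemoselectivity for the two activated carboxyl groups, secured by the phthalimide N–O esters being reduced at a far milder potential than the alkyl benzoate, the benzyl ethers or the arene.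

**Step 7**
Reactants: 11 20-methylhenicosyl 2,3-bis(benzyloxy)benzoate
Product: 12 Gentiside A (20-methylhenicosyl 2,3-dihydroxybenzoate)
Conditions: H2 (1 atm), 10 % Pd/C, EtOAc/THF, rt
Reagents that add atoms: none
Why: Catalytic hydrogenolysis of the two aryl benzyl ethers should free the catechol, while the saturated alkyl benzoate is inert to these conditions.

**Compound list**
1 | 2,3-dihydroxybenzoic acid | OC(=O)c1cccc(O)c1O | starting material
2 | benzyl 2,3-bis(benzyloxy)benzoate | O=C(OCc1ccccc1)c1cccc(OCc2ccccc2)c1OCc1ccccc1 | intermediate
3 | 2,3-bis(benzyloxy)benzoic acid | OC(=O)c1cccc(OCc2ccccc2)c1OCc1ccccc1 | intermediate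
4 | 9-bromononan-1-ol | OCCCCCCCCCBr | starting material
5 | 9-hydroxynonyl 2,3-bis(benzyloxy)benzoate | OCCCCCCCCCOC(=O)c1cccc(OCc2ccccc2)c1OCc1ccccc1 | intermediate
6 | 9-oxononyl 2,3-bis(benzyloxy)benzoate | O=CCCCCCCCCOC(=O)c1cccc(OCc2ccccc2)c1OCc1ccccc1 | intermediate
7 | 9-{[2,3-bis(benzyloxy)benzoyl]oxy}nonanoic acid | OC(=O)CCCCCCCCOC(=O)c1cccc(OCc2ccccc2)c1OCc1ccccc1 | intermediate
8 | 1,3-dioxoisoindolin-2-yl 9-{[2,3-bis(benzyloxy)benzoyl]oxy}nonanoate | O=C(CCCCCCCCOC(=O)c1cccc(OCc2ccccc2)c1OCc1ccccc1)ON1C(=O)c2ccccc2C1=O | intermediate
9 | 13-methyltetradecanoic acid | CC(C)CCCCCCCCCCCC(=O)O | starting material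
10 | 1,3-dioxoisoindolin-2-yl 13-methyltetradecanoate | CC(C)CCCCCCCCCCCC(=O)ON1C(=O)c2ccccc2C1=O | intermediate
11 | 20-methylhenicosyl 2,3-bis(benzyloxy)benzoate | CC(C)CCCCCCCCCCCCCCCCCCCOC(=O)c1cccc(OCc2ccccc2)c1OCc1ccccc1 | intermediate
12 | Gentiside A, 20-methylhenicosyl 2,3-dihydroxybenzoate | CC(C)CCCCCCCCCCCCCCCCCCCOC(=O)c1cccc(O)c1O | target

**Step count**
Total steps: 7. Longest linear sequence: 6 steps (steps 1, 2, 3, 4, 6, 7).

**Steps most likely to fail**

Step 6. The cross-coupling may be eroded by statistical homocoupling of each radical, by premature hydrogen capture or β-hydride elimination at the alkyl–nickel stage, and by fouling of the electrodes by the waxy substrates. The fallback forms the same CH2–CH2 bond by an alkyl–alkyl Suzuki–Miyaura coupling between a nucleophilic and an electrophilic carbon; it sets out from 3 and 9 and comes back to the route at 11. Acid 3 would be O-alkylated with commercial 8-bromooct-1-ene (C=CCCCCCCBr; K2CO3, DMF, 60 °C) to oct-7-en-1-yl 2,3-bis(benzyloxy)benzoate F1. Acid 9 would be converted by Hunsdiecker bromodecarboxylation in the Cristol–Firth form (HgO, Br2, CCl4, reflux, dark) into 1-bromo-12-methyltridecane F2. Anti-Markovnikov hydroboration of F1 with 9-BBN-H (THF, rt) should give 8-(9-borabicyclo[3.3.1]nonan-9-yl)octyl 2,3-bis(benzyloxy)benzoate F3. This would be coupled without isolation with F2 (Pd(OAc)2, PCy3, K3PO4·H2O, THF, rt) to give 11.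

Step 3. The oxidation may stall at the aldehyde stage in the poorly water-miscible medium, or the aldehyde may form a hemiacetal with unreacted alcohol that is oxidised to a dimeric ester. The fallback carries the carboxyl group at the acid oxidation level from the start; it sets out from 3 and comes back at 7. Commercial 9-bromononanoic acid (OC(=O)CCCCCCCCBr) would be esterified with isobutene (cat. H2SO4, CH2Cl2) to tert-butyl 9-bromononanoate F4. The potassium salt of 3 would be alkylated with F4 (K2CO3, DMF, 60 °C) to tert-butyl 9-{[2,3-bis(benzyloxy)benzoyl]oxy}nonanoate F5. Brief treatment with TFA/CH2Cl2 at rt should cleave only the tert-butyl ester and give 7.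

Step 7. Hydrogenolysis of the hindered benzyl ether next to the ester may remain incomplete because the waxy substrate is poorly soluble and the catalyst surface is blocked. The fallback is a protecting-group-free end game that makes the ester bond last; it sets out from 11 and comes back at 12. Saponification of 11 (NaOH, MeOH/THF, reflux) should give 20-methylhenicosan-1-ol F6, with recovery of acid 3. Appel bromination (CBr4, PPh3, CH2Cl2) would give 1-bromo-20-methylhenicosane F7. Unprotected 1 would then be alkylated selectively at the carboxylate with F7 (KHCO3, DMF, 70 °C), the phenols staying protonated under bicarbonate, to give 12.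

**Further compounds**
F1 | step 6 | oct-7-en-1-yl 2,3-bis(benzyloxy)benzoate | C=CCCCCCCOC(=O)c1cccc(OCc2ccccc2)c1OCc1ccccc1
F2 | step 6 | 1-bromo-12-methyltridecane | CC(C)CCCCCCCCCCCBr
F3 | step 6 | 8-(9-borabicyclo[3.3.1]nonan-9-yl)octyl 2,3-bis(benzyloxy)benzoate | O=C(OCCCCCCCCB1C2CCCC1CCC2)c1cccc(OCc2ccccc2)c1OCc1ccccc1
F4 | step 3 | tert-butyl 9-bromononanoate | CC(C)(C)OC(=O)CCCCCCCCBr
F5 | step 3 | tert-butyl 9-{[2,3-bis(benzyloxy)benzoyl]oxy}nonanoate | CC(C)(C)OC(=O)CCCCCCCCOC(=O)c1cccc(OCc2ccccc2)c1OCc1ccccc1
F6 | step 7 | 20-methylhenicosan-1-ol | CC(C)CCCCCCCCCCCCCCCCCCCO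
F7 | step 7 | 1-bromo-20-methylhenicosane | CC(C)CCCCCCCCCCCCCCCCCCCBr
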